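The data are simulated from invented constants; noise was put on by code.

- Fed substrate is conserved: it stands as substrate, target, isomer of the product or uncatalysed product. So the share asked is the split s = [target]/([target] + [isomer of the product]) times the fraction of those products that is not uncatalysed.

| flask | substrate | catalyst | remark | time |
|---|---|---|---|---|
| east | 2.2 M (fed, over 4.0 d) | 4 mM | run made earlier; the fed solution adds 1.0 times the starting volume |  |
| eta | 1.5 M (fed, over 4.0 d) | 4.0 mM | the fed solution adds 1.0 times the starting volume | 8.0 d |
| gamma | 1.5 M (fed, over 4.0 d) | 8.0 mM | the fed solution adds 1.0 times the starting volume | 8.0 d |
| beta | 1.5 M (fed, over 4.0 d) | 15 mM | the fed solution adds 1.0 times the starting volume | 8.0 d |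
| theta | 1.5 M (fed, over 4.0 d) | 30 mM | the fed solution adds 1.0 times the starting volume | 8.0 d |
| epsilon | 1.5 M (fed, over 4.0 d) | 60 mM | the fed solution adds 1.0 times the starting volume | 8.0 d |

east run (percent of the substrate charged)

| time / h | target / % | isomer of the product / % |
|---|---|---|
| 5.00 | 0 | 4 |
| 15.0 | 5 | 12 |
| 25.0 | 9 | 14 |
| 40.0 | 11 | 22 |

(each reading ± 1.5 percentage points)

- amounts are per litre of the starting volume; all of the dose is in the solution fed
- what was read earlier has a scatter of 1.5 percentage points, one standard deviation
- "hardly changes" means that all values lie within two and a half points (for a concentration: within two and a half percent of the largest)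
- percentages count the whole charge, also what has not yet gone in
- no earlier run changes the charge of catalyst; that part of a forecast is a guess

- share of target in all that became target or isomer of the product or uncatalysed product for eta, gamma, beta, theta, epsilon, in this order
- the shape of the row from first to last (hardly changes / rises, then falls / falls all the way / rises all the way / falls, then rises)

- The last east reading, at 40.0 h, gives 0.333, the east split. As a reading it carries the scatter, and it lies below the symmetric value 0.5, where neither target nor isomer of the product is favoured.
- Eta looks nearly like east, with the same catalyst charge and dosing time and less substrate, but eta is read later. Starting catalyst times time is 4.80 times the east value in eta and 72.0 times in epsilon.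
- This gives two cases. If the east split is a kinetic one, a selectivity set by two parallel catalysed routes, the catalyst speeds both and the split stays. If target and isomer of the product exchange, the split moves towards its equilibrium value, and the splits of the five flasks, all past east in catalyst times time, should lie close together.
- Both cases speak of the split; the other factor, the fraction not uncatalysed, is not read in east, and the charge of catalyst may shift it. Taking that fraction as steady across the five flasks, the reckoning here commits to a row that hardly changes, at the split times that unread fraction. This part is a guess, since no earlier run varies the catalyst.
- The forecast differs, giving 28%, 30%, 32%, 33% and 33.5%, so rises all the way, on the ground that “More catalyst suppresses that leak”.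
- The flasks give 35.9%, 36.2%, 36.1%, 36.0% and 36.0%: the row hardly changes.

    substrate + catalyst ⇌ target + catalyst, rate k1*[substrate]*[catalyst] forward; the back reaction follows from the equilibrium constant (K = 6.48, k = 0.00392 M⁻¹ s⁻¹)
    target + catalyst ⇌ isomer of the product + catalyst, rate k2*[catalyst]*[target] forward; the back reaction follows from the equilibrium constant (K = 0.970, k = 0.00200 M⁻¹ s⁻¹)
    isomer of the product + catalyst ⇌ substrate + catalyst, rate k3*[catalyst]*[isomer of the product] forward; the back reaction follows from the equilibrium constant (k = 0.0200 M⁻¹ s⁻¹)
    substrate → uncatalysed product (k = 8.66 × 10⁻⁶ s⁻¹)

- At 8.00 d the split in eta is 0.531 and in epsilon 0.510, both above the east split of 0.333. Epsilon stands beside the equilibrium split 0.508, which is thermodynamic control between these two species. Epsilon's split times 0.706, the fraction of its products that is not uncatalysed, gives its share. Part of the reason for its share of 36.0% is that isomer of the product falls back to target and that the reading comes at that time. Without the falling back epsilon gives 11.1%, and read at 80.0 d it gives 0.696%.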